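The dihydropyran ring is disconnected at the C-4–C-4a bond (chromene numbering: O-1, C-2 gem-dimethyl, C-3 prenyl, C-4 methylene, C-4a quaternary fusion carbon). The key step is an intramolecular alkylative dearomatisation: the phenolate of a hexasubstituted acylphloroglucinol attacks, through its lavandulyl-bearing carbon, a primary bromide held on the neighbouring tertiary ether oxygen. This closes the pyran, creates the C-4a stereocentre under control of C-3 and unveils the enol-ether triketone carbocycle. It exploits that C-4a is the ortho carbon of a phloroglucinol enolate and that both C10 units on C-4a are identically configured, so one building block, (R)-lavandulol, supplies both.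

Key step: step 12

Assumption: (R)-(−)-lavandulol is taken as a commercial, enantiopure starting material; the C-6 methine between the two ring carbonyls is a labile β-dicarbonyl centre, and the drawn (6S) keto form is assumed to arise by protonation of the enol anti to the axial lavandulyl group.

Abbreviations in names: prenyl = 3-methylbut-2-en-1-yl; (S)-lavandulyl = (2S)-5-methyl-2-(prop-1-en-2-yl)hex-4-en-1-yl; allyl = prop-2-en-1-yl; TIPS = triisopropylsilyl; TIPS-tether = (3S)-2,6-dimethyl-3-{[(triisopropylsilyl)oxy]methyl}hept-5-en-2-yl.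

Step 1
Reactants: 1 (R)-(−)-lavandulol, (2R)-5-methyl-2-(prop-1-en-2-yl)hex-4-en-1-ol
Product: 2 (R)-lavandulyl TIPS ether
Conditions: TIPSCl, imidazole, DMF, rt
Reagents that add atoms: triisopropylsilyl chloride, CC(C)[Si](Cl)(C(C)C)C(C)C
Why: Silyl ether formation on the unhindered primary alcohol; the bulky TIPS group is chosen because it should not migrate to the tertiary alkoxide of step 3, and the stereocentre is untouched.

Step 2
Reactants: 2 (R)-lavandulyl TIPS ether
Product: 3 tertiary alcohol (3S)-2,6-dimethyl-3-{[(triisopropylsilyl)oxy]methyl}hept-5-en-2-ol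
Conditions: Co(acac)2 (cat.), PhSiH3 (1.1 equiv), O2 (1 atm), i-PrOH–THF, 0 °C → rt
Reagents that add atoms: dioxygen, O=O
Why: Mukaiyama hydration (hydrogen-atom transfer from a cobalt hydride, then O2 capture) adds water in the Markovnikov sense and should favour the 1,1-disubstituted isopropenyl group over the trisubstituted prenyl alkene when the silane is limiting; the tertiary radical has no 5-exo partner and no stereocentre is formed.

Step 3
Reactants: 3 tertiary alcohol; 4 1,3,5-trifluorobenzene
Product: 6 aryl ether 1,3-difluoro-5-(TIPS-tether-oxy)benzene, via potassium alkoxide 5 (not isolated)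
Conditions: KN(SiMe3)2, THF, 0 °C; then 4 (5 equiv), DMF, 60 °C
Reagents that add atoms: none
Why: Nucleophilic aromatic substitution (SNAr) of one fluoride by the tertiary alkoxide, activated by the two other meta fluorines; the excess of 4 and the alkoxy group in 6 should stop the reaction at mono-substitution.

Step 4
Reactants: 6 aryl ether; 7 prenyl bromide (1-bromo-3-methylbut-2-ene)
Product: 9 1,3-difluoro-2-prenyl-5-(TIPS-tether-oxy)benzene, via aryllithium 8 (not isolated)
Conditions: n-BuLi, THF, −78 °C; then 7, −78 → −40 °C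
Reagents that add atoms: none
Why: Directed ortho-lithiation removes the most acidic ring proton, the one flanked by both fluorines, and the aryllithium is allylated by prenyl bromide (SN2) below the temperature of benzyne formation.

Step 5
Reactants: 1 (R)-(−)-lavandulol
Product: 10 (R)-lavandulyl triflate, (2R)-5-methyl-2-(prop-1-en-2-yl)hex-4-en-1-yl trifluoromethanesulfonate
Conditions: Tf2O, 2,6-lutidine, CH2Cl2, −78 °C; cold pentane/silica plug, used at once
Reagents that add atoms: triflic anhydride, O=S(=O)(OS(=O)(=O)C(F)(F)F)C(F)(F)F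
Why: Sulfonylation of the primary alcohol gives the only leaving group reactive enough for the −78 °C alkylation of step 6; the stereocentre is not involved and the reagent is used cold to avoid homoallyl participation.

Step 6
Reactants: 9 prenyl arene; 10 (R)-lavandulyl triflate
Product: 12 3,5-difluoro-2-[(S)-lavandulyl]-4-prenyl-1-(TIPS-tether-oxy)benzene, via aryllithium 11 (not isolated)
Conditions: s-BuLi, THF, −78 °C; then 10 (pentane), −78 → −50 °C
Reagents that add atoms: none
Why: A second directed ortho-lithiation occurs at one of the two equivalent positions flanked by fluorine and the ether oxygen, and SN2 alkylation by the primary triflate installs the C-bound lavandulyl group with its stereocentre untouched.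

Step 7
Reactants: 13 methyl 3,4-dihydroxybenzoate
Product: 14 methyl 3,4-bis(allyloxy)benzoate
Conditions: allyl bromide, K2CO3, DMF, 60 °C
Reagents that add atoms: allyl bromide, C=CCBr
Why: Williamson ether synthesis on both phenols; allyl ethers survive the organolithium, alkoxide and fluoride steps and come off at the end under neutral conditions.

Step 8
Reactants: 12 lavandulyl prenyl arene; 14 methyl 3,4-bis(allyloxy)benzoate
Product: 16 benzophenone [3,4-bis(allyloxy)phenyl][4,6-difluoro-3-(S)-lavandulyl-5-prenyl-2-(TIPS-tether-oxy)phenyl]methanone, via aryllithium 15 (not isolated)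
Conditions: n-BuLi, THF, −78 °C; then 14, −78 °C; aq NH4Cl
Reagents that add atoms: none
Why: Ortho-lithiation at the last ring C–H and acyl substitution on the ester give the ketone, because the hindered diaryl ketone should not be attacked a second time by the bulky aryllithium at −78 °C.

Step 9
Reactants: 16 difluoro benzophenone
Product: 17 [3,4-bis(allyloxy)phenyl]{3-(S)-lavandulyl-5-prenyl-2-(TIPS-tether-oxy)-4,6-bis[2-(trimethylsilyl)ethoxy]phenyl}methanone
Conditions: Me3SiCH2CH2OH, NaH, DMF, 0 → 60 °C
Reagents that add atoms: 2-(trimethylsilyl)ethanol, C[Si](C)(C)CCO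
Why: Twofold SNAr of the fluorides ortho and para to the ketone by a hydroxide surrogate that leaves the ring a neutral ether after the first substitution, so the second fluoride stays activated.

Step 10
Reactants: 17 bis[2-(trimethylsilyl)ethyl] ether
Product: 18 triol [3,4-bis(allyloxy)phenyl]{2,4-dihydroxy-6-{[(3S)-3-(hydroxymethyl)-2,6-dimethylhept-5-en-2-yl]oxy}-5-(S)-lavandulyl-3-prenylphenyl}methanone
Conditions: Bu4NF, THF–DMF, rt → 50 °C; aq NH4Cl
Reagents that add atoms: none
Why: Fluoride cleaves the primary silyl ether and fragments both 2-(trimethylsilyl)ethyl aryl ethers (β-elimination with loss of ethene); the basic medium keeps the ortho-alkenyl phenols from acid-catalysed chroman formation.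

Step 11
Reactants: 18 triol
Product: 19 bromide [3,4-bis(allyloxy)phenyl]{6-{[(3R)-3-(bromomethyl)-2,6-dimethylhept-5-en-2-yl]oxy}-2,4-dihydroxy-5-(S)-lavandulyl-3-prenylphenyl}methanone
Conditions: CBr4, PPh3, CH2Cl2, 0 °C
Reagents that add atoms: carbon tetrabromide, BrC(Br)(Br)Br
Why: Appel bromination converts only the aliphatic primary alcohol, since aryloxyphosphonium ions from the phenols cannot be substituted and revert on work-up; the neutral medium avoids premature cyclisation.

Step 12
Reactants: 19 bromide
Product: 21 (3S,4aR,6S)-8-[3,4-bis(allyloxy)benzoyl]-2,2-dimethyl-3,6-diprenyl-4a-[(S)-lavandulyl]-3,4-dihydro-2H-chromene-5,7(4aH,6H)-dione, via caesium phenolate 20 (not isolated)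
Conditions: Cs2CO3 (2.5 equiv), DMF (0.005 M), 50 °C; aq NaH2PO4
Reagents that add atoms: none
Why: Cs2CO3 deprotonates the hydroxyl para to the ketone, and the ambident phenolate attacks through ring carbon C-4a (ortho to the phenolate oxygen, bearing the lavandulyl group) the primary bromide in an SN2 displacement, giving a cyclohexadienone that is obtained as its β-triketone tautomer. The closest known reaction type is the alkylative dearomatisation of acylphloroglucinols (phenol ortho-C-alkylation), here made intramolecular. The dihydropyran closes in a 6-(enolendo)-exo-tet mode. The new quaternary stereocentre C-4a is set by the tether stereocentre C-3 through a chair-like transition state with the C-3 prenyl group equatorial, which places the lavandulyl group axial and trans to it, i.e. (4aR); C-6 is set on protonation anti to the lavandulyl group and remains a labile centre. The step needs C- over O-alkylation, C-4a over the aroyl-bearing C-8, and cyclisation over intermolecular reaction: O-alkylation would need an eight-membered ring, attack at C-8 is hindered and would destroy the hydrogen-bonded vinylogous acid, and high dilution suppresses intermolecular paths.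

Step 13
Reactants: 21 bis(allyl ether)
Product: 22 target, (3S,4aR,6S)-8-(3,4-dihydroxybenzoyl)-2,2-dimethyl-3,6-diprenyl-4a-[(S)-lavandulyl]-3,4-dihydro-2H-chromene-5,7(4aH,6H)-dione
Conditions: Pd(PPh3)4 (cat.), PhSiH3, CH2Cl2, rt
Reagents that add atoms: none
Why: Deallylation of the two aryl allyl ethers through π-allyl complexes of zerovalent palladium (Tsuji–Trost ionisation) with PhSiH3 as hydride donor releases propene under neutral conditions, so the acidic β-triketone should not be C-allylated and the other alkenes and the enol ether are untouched.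

Compound list
1 | (R)-(−)-lavandulol | OC[C@H](CC=C(C)C)C(C)=C | starting material
2 | (R)-lavandulyl TIPS ether | CC(C)[Si](C(C)C)(C(C)C)OC[C@H](CC=C(C)C)C(C)=C | intermediate
3 | (3S)-2,6-dimethyl-3-{[(triisopropylsilyl)oxy]methyl}hept-5-en-2-ol | CC(C)[Si](C(C)C)(C(C)C)OC[C@H](CC=C(C)C)C(C)(C)O | intermediate
4 | 1,3,5-trifluorobenzene | Fc1cc(F)cc(F)c1 | starting material
5 | potassium alkoxide of 3 | CC(C)[Si](C(C)C)(C(C)C)OC[C@H](CC=C(C)C)C(C)(C)[O-].[K+] | intermediate (not isolated)
6 | 1,3-difluoro-5-(TIPS-tether-oxy)benzene | CC(C)[Si](C(C)C)(C(C)C)OC[C@H](CC=C(C)C)C(C)(C)Oc1cc(F)cc(F)c1 | intermediate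
7 | prenyl bromide | CC(C)=CCBr | starting material
8 | 2,6-difluoro-4-(TIPS-tether-oxy)phenyllithium | CC(C)[Si](C(C)C)(C(C)C)OC[C@H](CC=C(C)C)C(C)(C)Oc1cc(F)c([Li])c(F)c1 | intermediate (not isolated)
9 | 1,3-difluoro-2-prenyl-5-(TIPS-tether-oxy)benzene | CC(C)[Si](C(C)C)(C(C)C)OC[C@H](CC=C(C)C)C(C)(C)Oc1cc(F)c(CC=C(C)C)c(F)c1 | intermediate
10 | (R)-lavandulyl triflate | FC(F)(F)S(=O)(=O)OC[C@H](CC=C(C)C)C(C)=C | intermediate
11 | aryllithium from 9, lithiated ortho to the ether oxygen | CC(C)[Si](C(C)C)(C(C)C)OC[C@H](CC=C(C)C)C(C)(C)Oc1cc(F)c(CC=C(C)C)c(F)c1[Li] | intermediate (not isolated)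
12 | 3,5-difluoro-2-[(S)-lavandulyl]-4-prenyl-1-(TIPS-tether-oxy)benzene | CC(C)[Si](C(C)C)(C(C)C)OC[C@H](CC=C(C)C)C(C)(C)Oc1cc(F)c(CC=C(C)C)c(F)c1C[C@H](CC=C(C)C)C(C)=C | intermediate
13 | methyl 3,4-dihydroxybenzoate | COC(=O)c1ccc(O)c(O)c1 | starting material
14 | methyl 3,4-bis(allyloxy)benzoate | COC(=O)c1ccc(OCC=C)c(OCC=C)c1 | intermediate
15 | aryllithium from 12, lithiated at the last ring C–H | CC(C)[Si](C(C)C)(C(C)C)OC[C@H](CC=C(C)C)C(C)(C)Oc1c([Li])c(F)c(CC=C(C)C)c(F)c1C[C@H](CC=C(C)C)C(C)=C | intermediate (not isolated)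
16 | [3,4-bis(allyloxy)phenyl][4,6-difluoro-3-(S)-lavandulyl-5-prenyl-2-(TIPS-tether-oxy)phenyl]methanone | CC(C)[Si](C(C)C)(C(C)C)OC[C@H](CC=C(C)C)C(C)(C)Oc1c(C(=O)c2ccc(OCC=C)c(OCC=C)c2)c(F)c(CC=C(C)C)c(F)c1C[C@H](CC=C(C)C)C(C)=C | intermediate
17 | bis[2-(trimethylsilyl)ethyl] ether of the 4,6-dihydroxy benzophenone | CC(C)[Si](C(C)C)(C(C)C)OC[C@H](CC=C(C)C)C(C)(C)Oc1c(C(=O)c2ccc(OCC=C)c(OCC=C)c2)c(OCC[Si](C)(C)C)c(CC=C(C)C)c(OCC[Si](C)(C)C)c1C[C@H](CC=C(C)C)C(C)=C | intermediate
18 | triol (two ring phenols, primary alcohol on the tether) | OC[C@H](CC=C(C)C)C(C)(C)Oc1c(C(=O)c2ccc(OCC=C)c(OCC=C)c2)c(O)c(CC=C(C)C)c(O)c1C[C@H](CC=C(C)C)C(C)=C | intermediate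
19 | primary bromide of 18 | BrC[C@H](CC=C(C)C)C(C)(C)Oc1c(C(=O)c2ccc(OCC=C)c(OCC=C)c2)c(O)c(CC=C(C)C)c(O)c1C[C@H](CC=C(C)C)C(C)=C | intermediate
20 | caesium phenolate of 19 (oxygen para to the ketone) | BrC[C@H](CC=C(C)C)C(C)(C)Oc1c(C(=O)c2ccc(OCC=C)c(OCC=C)c2)c(O)c(CC=C(C)C)c([O-])c1C[C@H](CC=C(C)C)C(C)=C.[Cs+] | intermediate (not isolated)
21 | (3S,4aR,6S)-8-[3,4-bis(allyloxy)benzoyl]-2,2-dimethyl-3,6-diprenyl-4a-[(S)-lavandulyl]-3,4-dihydro-2H-chromene-5,7(4aH,6H)-dione | C=C(C)[C@@H](CC=C(C)C)C[C@@]12C[C@H](CC=C(C)C)C(C)(C)OC1=C(C(=O)c1ccc(OCC=C)c(OCC=C)c1)C(=O)[C@@H](CC=C(C)C)C2=O | intermediate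
22 | target CNP0250793.1 | C=C(C)[C@@H](CC=C(C)C)C[C@@]12C[C@H](CC=C(C)C)C(C)(C)OC1=C(C(=O)c1ccc(O)c(O)c1)C(=O)[C@@H](CC=C(C)C)C2=O | target

Total step count: 13. Longest linear sequence: 11 steps (steps 1, 2, 3, 4, 6, 8, 9, 10, 11, 12, 13).

Steps most likely to fail

Step 12 (key step). The SN2 displacement at the β-branched primary carbon may be slow, so that E2 loss of HBr, intermolecular O-alkylation or closure onto the aroyl-bearing carbon could compete; facial control at C-4a may also be incomplete. The fallback sets out from triol 18 and closes the ring under Mitsunobu conditions (PPh3, DIAD, toluene, 0 °C → rt). The acidic vinylogous-acid phenol protonates the betaine and its ring carbon C-4a displaces the alkoxyphosphonium group of the tether intramolecularly. This avoids base and halide and returns directly to 21; no new compound is made on the way (F0).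

Step 9. Substitution at the two flanked fluorides may be sluggish because the di-ortho-substituted ketone is twisted out of conjugation, and forcing conditions could isomerise the prenyl or allyl groups. The fallback sets out from 16 and moves the second C–O bond formation to after the dearomatisation:
- One equivalent of NaOCH2CH2SiMe3 in toluene (sodium chelation to the ketone directs attack to the ortho fluoride) should give the mono-ether with the para fluoride retained F1.
- Bu4NF should give the fluoro phenol alcohol F2, and CBr4/PPh3 the fluoro phenol bromide F3.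
- Cs2CO3 in dilute DMF should cyclise the phenolate para to C-4a to the 5-fluoro cross-conjugated dienone F4.
- The C-5 fluoride of F4 is a vinylogous acyl fluoride, and aqueous LiOH in THF should hydrolyse it by addition–elimination, which comes back to the route at 21.

Step 6. The basic aryllithium may cause E2 elimination of the triflate (its β-hydrogen is allylic), may deprotonate the prenyl methylene laterally, or may collapse to a benzyne if alkylation is slow. The fallback reverses the polarity of the coupling:
- From 9, lithiation and an iodine quench should give the aryl iodide F5.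
- From 1, I2/PPh3/imidazole should give (R)-lavandulyl iodide F6, and Zn dust with LiCl in THF lavandulylzinc iodide F7.
- Negishi coupling of F5 and F7 (Pd(OAc)2, SPhos, THF, 50 °C) comes back to the route at 12.

Further compounds
F0 | step 12 | none | none
F1 | step 9 | mono[2-(trimethylsilyl)ethyl] ether of 16 (ortho to the ketone), para fluoride retained | CC(C)[Si](C(C)C)(C(C)C)OC[C@H](CC=C(C)C)C(C)(C)Oc1c(C(=O)c2ccc(OCC=C)c(OCC=C)c2)c(OCC[Si](C)(C)C)c(CC=C(C)C)c(F)c1C[C@H](CC=C(C)C)C(C)=C
F2 | step 9 | fluoro phenol alcohol (analogue of 18 with fluorine para to the ketone) | OC[C@H](CC=C(C)C)C(C)(C)Oc1c(C(=O)c2ccc(OCC=C)c(OCC=C)c2)c(O)c(CC=C(C)C)c(F)c1C[C@H](CC=C(C)C)C(C)=C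
F3 | step 9 | fluoro phenol bromide (analogue of 19 with fluorine para to the ketone) | BrC[C@H](CC=C(C)C)C(C)(C)Oc1c(C(=O)c2ccc(OCC=C)c(OCC=C)c2)c(O)c(CC=C(C)C)c(F)c1C[C@H](CC=C(C)C)C(C)=C
F4 | step 9 | 5-fluoro dienone, 8-[3,4-bis(allyloxy)benzoyl]-5-fluoro-2,2-dimethyl-3,6-diprenyl-4a-[(S)-lavandulyl]-3,4-dihydro-2H-chromen-7(4aH)-one | C=C(C)[C@@H](CC=C(C)C)C[C@@]12C[C@H](CC=C(C)C)C(C)(C)OC1=C(C(=O)c1ccc(OCC=C)c(OCC=C)c1)C(=O)C(CC=C(C)C)=C2F
F5 | step 6 | aryl iodide, 3,5-difluoro-2-iodo-4-prenyl-1-(TIPS-tether-oxy)benzene | CC(C)[Si](C(C)C)(C(C)C)OC[C@H](CC=C(C)C)C(C)(C)Oc1cc(F)c(CC=C(C)C)c(F)c1I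
F6 | step 6 | (R)-lavandulyl iodide | IC[C@H](CC=C(C)C)C(C)=C
F7 | step 6 | lavandulylzinc iodide | I[Zn]C[C@H](CC=C(C)C)C(C)=C
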